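The readings were generated by integration with made-up constants, and the scatter is random.

You wanted a quick number, but I could not read one off the runs: none of them carries the charge of any flask you asked about.

| flask | electrophile | nucleophile | free base | remark | time |
|---|---|---|---|---|---|
| violet | 0.30 M | 2.7 equiv | 1.1 equiv | run made earlier |  |
| blue | 0.30 M | 10 equiv | 1.1 equiv | run made earlier |  |
| teal | 0.22 M | 2 equiv | 1.1 equiv | run made earlier |  |
| south | 0.20 M | 2.00 equiv | 1.10 equiv |  | 12 h |
| south-east | 0.30 M | 8.00 equiv | 2.20 equiv |  | 12 h |
| west | 1.0 M | 2.00 equiv | 0.550 equiv |  | 12 h |
| north | 0.15 M | 4.00 equiv | 1.10 equiv |  | 12 h |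
| north-east | 0.30 M | 2.00 equiv | 1.10 equiv |  | 12 h |
| south-west | 0.080 M | 4.00 equiv | 0.280 equiv |  | 12 h |

| run | time / h | target / % | electrophile / % |
|---|---|---|---|
| violet | 2.50 | 56.9 | 21.3 |
| violet | 5.00 | 66.1 | 8.0 |
| violet | 8.00 | 70.0 | 3.5 |
| violet | 10.0 | 71.0 | 1.8 |
| violet | 12.0 | 71.7 | 1.4 |
| blue | 1.00 | 79.1 | 7.0 |
| blue | 2.00 | 80.7 | 1.0 |
| blue | 3.00 | 80.4 | 0 |
| blue | 6.00 | 79.9 | 0 |
| blue | 12.0 | 79.8 | 0.3 |
| teal | 1.00 | 26.4 | 63.2 |
| teal | 3.00 | 44.2 | 33.7 |
| teal | 6.00 | 54.2 | 18.4 |
| teal | 8.00 | 57.6 | 13.0 |
| teal | 12.0 | 61.7 | 7.8 |

(each reading ± 0.3 percentage points)

1. all flasks from highest to lowest amount of target, in percent of the electrophile charged, at 12 h (south / south-east / west / north / north-east / south-west)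
2. the same order at 40 min (south / south-east / west / north / north-east / south-west)
3. the amount of target, in percent of the electrophile charged of the flask you put first, at 12 h
4. the amount of target, in percent of the electrophile charged of the flask you put last, at 12 h

- what was read earlier has a scatter of 0.3 percentage points, one standard deviation

So I split the target into a large part and a small correction. The large part is the share of consumed electrophile that ended as target, a selectivity. Near the end it read 80.0% in blue and 66.9% in teal. I supposed that the share stood below a ceiling by an amount inversely proportional to the nucleophile equivalents. The two readings gave that shortage constant as 0.328 and the ceiling as 83.3%. Violet, kept as a test, read 72.7%, which was 1.5 percentage points above the line, and I accepted that error. The line gave 79.2% at 8.00 equiv and 75.1% at 4.00 equiv.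

The correction is the electrophile still unconsumed. For it I used a clock, nucleophile concentration times time, and assumed that equal clocks meant equal consumption. The runs could not test free base, since each held 1.1 equiv, so I ignored it. South matched teal at 10.9 h, where interpolation gave 60.6%. South-west matched violet at 4.74 h, close to the reading with 8.0% left, so I put it at 69.1%. North, past the violet reading with 3.5% left, came to 72.5%. South-east I put at the full 79.2%. West and north-east I put under 66.9% and over south. The clock of west was longer than that of north-east, so I put west first of the two. At 40 min I ranked south-east, west, north, north-east, south, south-west, with north and north-east level on the clock and north ahead on share.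

Your hunch, the forecast, was south-east > north > north-east > west > south > south-west, and at 40 min south-east > west > north-east > north > south > south-west, with 78% and 42%, calling south-west “dilute and base-starved”, and its first order parted from mine below north. The simulation gave south-east > north > south-west > west > north-east > south, with 79.5% and 61.2%, and at 40 min south-east > west > north > north-east > south > south-west.

    electrophile + nucleophile → acid set free + target (k = 0.996 M⁻¹ h⁻¹)
    2 electrophile → homo dimer (k = 0.293 M⁻¹ h⁻¹)
    acid set free + free base ⇌ salt of the base (K = 3500 M⁻¹, k = 2.53 M⁻¹ h⁻¹)
    target ⇌ isomer of the product (K = 0.210, k = 0.320 h⁻¹)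
    nucleophile + acid set free ⇌ protonated nucleophile, settled at all times (K = 8800 M⁻¹)

North, with 99.0% of its electrophile consumed, held 75.3%, a share of 76.1% against my 75.1%. The neighbouring flask was south with its nucleophile cut to 0.800 equiv, less than in any earlier run. The line gave it a share of 42.3%. With 28.0% of its electrophile remaining, that came to 30.5% of target. That neighbouring flask kept 11% of its nucleophile unbound and held 6.20% of the isomer of the product. Its target stood at 29.8%.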